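The pitfall opened the meeting: a time constant read off a run is no constant if the loss follows [reagent] and [reagent] sinks under it.

all flasks: free catalyst 20 mM; impurity 2.5 mM
- red: left-handed substrate 1 M; right-handed substrate 1 M; reagent 0.40 M; run made earlier
- blue: left-handed substrate 1 M; right-handed substrate 1 M; reagent 0.60 M; run made earlier
- flask: left-handed substrate 1.0 M; right-handed substrate 1.0 M; reagent 0.800 M; time 3.0 min

| run | time / min | left-handed substrate / % | right-handed substrate / % |
|---|---|---|---|
| red | 0.200 | 48.2 | 49.2 |
| red | 0.333 | 48.1 | 49.7 |
| red | 0.500 | 47.9 | 47.0 |
| red | 0.833 | 49.1 | 48.8 |
| red | 1.33 | 45.1 | 49.3 |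
| red | 2.50 | 43.5 | 48.1 |
| blue | 0.417 | 46.6 | 49.2 |
| blue | 0.833 | 44.6 | 49.9 |
| blue | 1.33 | 43.5 | 47.3 |
| blue | 1.50 | 42.3 | 49.2 |
| blue | 2.00 | 39.7 | 47.6 |
| blue | 2.50 | 37.8 | 47.2 |

(each reading ± 1 percentage point)

- free catalyst is single-handed; left-handed substrate and right-handed substrate are mirror images of each other, charged as a racemate, each of them at the stated concentration
- an excess is the difference of the two amounts in percent of their sum
- an excess is below zero if the other one leads

- part of the left-handed substrate and right-handed substrate charged together that has reacted at 3.0 min
- excess of left-handed product over right-handed product in the product at 3.0 min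
- excess of right-handed substrate over left-handed substrate among what is left of the two at 3.0 min

The chair asked what carries from red and blue to the flask. I offered my own pseudo-first-order picture, assuming one reagent per substrate reacted: replace falling [reagent] by its mean, the charge less half of what has reacted. The last readings give a mean of 0.316 M and κ of 0.176 /M/min in red, and 0.450 M and 0.249 /M/min in blue. Each rests on readings with scatter 1 percentage point, so we took as κ, the logarithmic loss of left-handed substrate per minute and per molar of mean reagent, their mean 0.212 /M/min. κ is read at one charge of catalyst and one of impurity, and these match in red, blue and the flask. The ratio of the logarithmic losses, the selectivity factor, reads 4.35.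

For the flask I tried 20.0 % reacted, so mean reagent 0.600 M. That leaves 34.1 % left-handed and 45.8 % right-handed substrate, which returns c, the part reacted, of 20.1 %, with eP, the excess of left-handed product, of 58.2 % and eS, the excess of right-handed substrate, of 14.6 %. The chair doubted the mean, so I took a logarithmic mean instead, 0.576 M. It shifts the left-handed share by 0.53 points, against a reading's scatter of 1 point.

The forecast stood higher on each, at c 25.5 %, eP 65 % and eS 22 %, noting “Reagent (40% equivalent) is not limiting”.

The flask gives c 19.0 %, eP 59.9 % and eS 14.1 %.

    reagent + free catalyst + left-handed substrate → free catalyst + left-handed product (k = 0.289 /M²/s)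
    reagent + free catalyst + right-handed substrate → free catalyst + right-handed product (k = 0.0632 /M²/s)
    free catalyst + impurity → spent catalyst (k = 57.0 /M/s)
    2 free catalyst ⇌ resting dimer, settled at all times (K = 19.0 /M)

In the flask, reagent stands at 52.4 % of its charge at 3.00 min. With the actual c, its mean is 0.610 M, and κ then gives left-handed substrate 33.9 % against 34.8 %. A neighbouring flask, the same but charged with 0.20 M reagent, reaches c 5.18 %, so its mean reagent is 0.148 M. There κ gives left-handed product 4.51 %, and that flask holds 4.23 %.

Readings and results come from a simulation from invented constants; noise was put on by code.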